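The plan cuts the cyclopentane ring of the indane at C2–C3 and removes one methyl group from the exocyclic C2=C(CH3)2 alkene. That alkene ends in two identical methyl groups, so a C2≡C–CH3 alkyne and one methyl nucleophile build it with the same result in either geometric sense. In a single operation palladium activates a benzylic chloride at C3, C3 adds 5-exo-dig to the alkyne (C2–C3 bond, ring closed), and methylboronic acid caps the vinylpalladium (C–CH3 bond). The precursor is a propargylic diarylmethane. Its C1 carries H, prop-1-ynyl, benzodioxane carbon C8′ and ring A, whose C3a, C7 and C6 bear CH2Cl, CHO and OTBS.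

Key step: step 16

Remark on locants: indane C1, C2, C3, C3a, C4–C7, C7a (ring A is its benzene ring); benzodioxane O1′, C2′, C3′, O4′, C4a′, C5′–C8′, C8a′ (ring B is its benzene ring); these locants are kept for all intermediates.
Assumption: the facial sense of step 11 is taken from the magnesium chelate model of tert-leucine ester aldimines; the (R)-amino ester is equally available should the sense prove opposite.

Step 1
Reactants: 1 3-methylbut-2-en-1-ol
Product: 2 [(2R)-3,3-dimethyloxiran-2-yl]methanol
Conditions: Ti(OiPr)4 (cat.), D-(−)-diisopropyl tartrate (cat.), tBuOOH, 4 Å MS, CH2Cl2, −20 °C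
Reagents that add atoms: tert-butyl hydroperoxide, CC(C)(C)OO
Why: Sharpless asymmetric epoxidation of a trisubstituted allylic alcohol; the D-(−)-tartrate directs oxygen to the face that makes the secondary epoxide carbon R, which the inversion in step 4 turns into (S)-C2′.

Step 2
Reactants: 2 [(2R)-3,3-dimethyloxiran-2-yl]methanol
Product: 3 [(2R)-3,3-dimethyloxiran-2-yl]methyl 3-nitrobenzenesulfonate
Conditions: 3-O2NC6H4SO2Cl, Et3N, DMAP (cat.), CH2Cl2, −10 °C; recrystallisation
Reagents that add atoms: 3-nitrobenzenesulfonyl chloride, O=S(=O)(Cl)c1cccc([N+](=O)[O-])c1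
Why: Sulfonylation of the primary alcohol leaves the epoxide and its stereocentre untouched and gives a crystalline, very reactive primary electrophile whose enantiopurity can be raised by recrystallisation.

Step 3
Reactants: 4 2-hydroxy-3-methoxy-5-methylbenzaldehyde
Product: 5 2,3-dihydroxy-5-methylbenzaldehyde
Conditions: BBr3, CH2Cl2, −78 → 0 °C; H2O
Reagents that add atoms: none
Why: Lewis-acid cleavage of an aryl methyl ether, which at low temperature spares the formyl group, as is routine for ortho-vanillin-type substrates.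

Step 4
Reactants: 5 2,3-dihydroxy-5-methylbenzaldehyde; 3 [(2R)-3,3-dimethyloxiran-2-yl]methyl 3-nitrobenzenesulfonate
Product: 8 ring B aldehyde (2′S)-8′-formyl-6′-methyl-2′-[2-(triethylsilyloxy)propan-2-yl]-2′,3′-dihydro-1′,4′-benzodioxine, via epoxy ether phenoxide 6 (not isolated), via tertiary sodium alkoxide 7 (not isolated)
Conditions: NaH (2.0 equiv), DMF, 0 °C; 3, rt then 70 °C; Et3SiCl, 0 °C
Reagents that add atoms: chlorotriethylsilane, CC[Si](Cl)(CC)CC
Why: Williamson alkylation followed by 6-exo-tet epoxide opening: in the dianion the O4′ oxide, which is not conjugated with the formyl group, is the better nucleophile and displaces the primary sulfonate, the O1′ phenoxide then attacks the less substituted epoxide carbon with inversion so that R becomes (S)-C2′, and the tertiary alkoxide set free is silylated in the same flask.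

Step 5
Reactants: 8 ring B aldehyde
Product: 9 (E)-3-(ring B)prop-2-enal (the CHO of 8 extended to CH=CH–CHO)
Conditions: Ph3P=CHCHO, toluene, 90 °C
Reagents that add atoms: (triphenylphosphoranylidene)acetaldehyde, O=CC=P(c1ccccc1)(c1ccccc1)c1ccccc1
Why: Wittig olefination with a stabilised ylide extends the aryl aldehyde by two carbons and gives the E-enal.

Step 6
Reactants: 9 (E)-enal; 10 tert-butyl (S)-2-amino-3,3-dimethylbutanoate
Product: 11 (E,E)-1-azadiene (aldimine of 9 carrying the (S)-tert-leucine tert-butyl ester)
Conditions: 4 Å MS, CH2Cl2, rt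
Reagents that add atoms: tert-butyl (S)-2-amino-3,3-dimethylbutanoate (10), CC(C)(C)[C@H](N)C(=O)OC(C)(C)C
Why: Imine condensation over molecular sieves attaches the chiral auxiliary to the acceptor without creating a stereocentre.

Step 7
Reactants: 12 2-bromo-6-hydroxybenzaldehyde
Product: 13 2-bromo-3-(chloromethyl)-6-hydroxybenzaldehyde
Conditions: (CH2O)n, conc. HCl, rt
Reagents that add atoms: formaldehyde (from paraformaldehyde), C=O; hydrogen chloride, Cl
Why: Blanc chloromethylation at the position para to the hydroxyl and meta to the formyl group (C3a), the same preference as for salicylaldehyde itself, brings in the C3 carbon that the bromophenol lacks.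

Step 8
Reactants: 13 2-bromo-3-(chloromethyl)-6-hydroxybenzaldehyde
Product: 14 2-bromo-6-hydroxy-3-(hydroxymethyl)benzaldehyde
Conditions: NaHCO3, acetone/H2O, rt, high dilution
Reagents that add atoms: water, O
Why: Solvolysis of a para-hydroxybenzylic chloride is fast under bicarbonate buffering (ionisation assisted by the para oxygen) and gives the benzylic alcohol.

Step 9
Reactants: 14 2-bromo-6-hydroxy-3-(hydroxymethyl)benzaldehyde
Product: 15 2-bromo-6-(tert-butyldimethylsilyloxy)-3-[(tert-butyldimethylsilyloxy)methyl]benzaldehyde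
Conditions: TBSCl (2.3 equiv), imidazole, DMF, rt
Reagents that add atoms: tert-butyldimethylsilyl chloride, CC(C)(C)[Si](C)(C)Cl
Why: Standard silylation protects phenol and primary alcohol in one operation, and the aryl and alkyl silyl ethers differ enough in acid lability to be told apart in step 14.

Step 10
Reactants: 15 bis-silylated bromoaldehyde
Product: 16 ring A bromide 2-{2-bromo-6-(tert-butyldimethylsilyloxy)-3-[(tert-butyldimethylsilyloxy)methyl]phenyl}-1,3-dioxolane
Conditions: (Me3SiOCH2)2, TMSOTf (cat.), CH2Cl2, −78 → −20 °C; pyridine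
Reagents that add atoms: 1,2-bis(trimethylsilyloxy)ethane, C[Si](C)(C)OCCO[Si](C)(C)C
Why: TMSOTf-catalysed aprotic acetalisation works on hindered aldehydes and spares silyl ethers, and the masked formyl group then tolerates the organomagnesium reagent and the strong bases of steps 11–13.

Step 11
Reactants: 16 ring A bromide; 11 (E,E)-1-azadiene
Product: 19 (R)-3,3-diarylpropanal (C1 bears CH2CHO; ring A of 16 at C7a; ring B of 8 at C8′), via arylmagnesium bromide 17 (not isolated), via adduct aldimine 18 (not isolated)
Conditions: 16, Mg, I2 (cat.), THF, 45 °C; added to 11, THF, −55 → −30 °C; aq. AcOH/NaOAc buffer, rt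
Reagents that add atoms: water, O
Why: Auxiliary-controlled 1,4-addition of a Grignard reagent to a chiral α,β-unsaturated aldimine: magnesium is chelated by the imine nitrogen and the ester carbonyl, the s-cis azadiene takes up the aryl group on the face away from the tert-butyl group, which sets C1 as R, a stoichiometric organomagnesium reagent being chosen over a catalytic arylboron addition because the aryl group is substituted at both ortho positions, and buffered hydrolysis frees aldehyde and auxiliary while the dioxolane stays on.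

Step 12
Reactants: 19 (R)-3,3-diarylpropanal
Product: 20 enol triflate of 19 (C1–CH=CH–OTf; mainly Z; both isomers are carried on)
Conditions: PhNTf2, then KN(SiMe3)2 added last, THF, −78 °C
Reagents that add atoms: N-phenylbis(trifluoromethanesulfonimide), O=S(=O)(N(c1ccccc1)S(=O)(=O)C(F)(F)F)C(F)(F)F
Why: O-sulfonylation of the potassium enolate under internal quench suppresses self-aldol reaction, and since the aldehyde has only one enolisable position the new double bond starts at C2, next to C1, without any added carbon.

Step 13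
Reactants: 20 enol triflate
Product: 22 protected propargylic diarylmethane (C1 bears prop-1-ynyl; ring A and ring B as in 19), via lithium acetylide 21 (not isolated)
Conditions: LiN(iPr)2 (2.2 equiv), THF, −78 °C; MeI, DMPU, −78 °C → rt
Reagents that add atoms: iodomethane, CI
Why: Base-induced elimination of triflate makes the triple bond on the unchanged chain so that it sits directly on C1 (a one-carbon aldehyde-to-alkyne homologation would have left a CH2 in between), the second equivalent of amide stores the alkyne as its acetylide, which lowers the acidity of the hindered C1–H, and SN2 methylation completes the prop-1-ynyl group.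

Step 14
Reactants: 22 protected propargylic diarylmethane
Product: 23 hydroxy aldehyde (ring A: C3a–CH2OH; C7–CHO; C6–OTBS; ring B side chain C(CH3)2OH free)
Conditions: 1 M aq. HCl, THF, 0 °C → rt
Reagents that add atoms: water, O
Why: Mild acid hydrolysis removes the dioxolane, the primary benzylic TBS ether and the tertiary TES ether together, whereas aryl TBS ethers are cleaved much more slowly under acidic conditions.

Step 15
Reactants: 23 hydroxy aldehyde
Product: 24 benzylic chloride (1R,2′S), the cyclisation precursor with C3a–CH2Cl; C7–CHO; C6–OTBS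
Conditions: PPh3, CCl4, CH2Cl2, 0 °C → rt; used without storage
Reagents that add atoms: carbon tetrachloride, ClC(Cl)(Cl)Cl
Why: Appel chlorination runs under neutral conditions and converts only the primary benzylic alcohol, leaving the tertiary alcohol, aldehyde, alkyne and aryl silyl ether alone.

Step 16
Reactants: 24 benzylic chloride; 25 methylboronic acid
Product: 28 O-tert-butyldimethylsilyl diaporindene G, via benzylpalladium chloride 26 (not isolated), via vinylpalladium chloride 27 (not isolated)
Conditions: Pd(PPh3)4 (5–10 mol %), 25 (3 equiv), anhydrous K3PO4, degassed dioxane, 70–80 °C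
Reagents that add atoms: methylboronic acid (25), CB(O)O
Why: Zerovalent palladium inserts into the benzylic C3–Cl bond to give 26, which has no β-hydrogen, syn carbopalladation of the tethered C2≡C bond gives 27, and methyl transfer from boron followed by reductive elimination installs the second methyl group. The closest known reaction type is the domino intramolecular alkyne carbopalladation/Suzuki–Miyaura capture used for tetrasubstituted exocyclic alkenes. The cyclopentane ring (C1–C2–C3–C3a–C7a) closes in the 5-exo-dig mode, because a 6-endo syn addition would require a trans-configured endocyclic alkenylpalladium in a six-membered ring. No stereocentre is formed: C1 and C2′ are spectators, and the geometry of 27 does not matter because both outer alkene substituents end up as methyl. The selectivity needed is ring closure before methyl capture, and it is secured by the three-atom tether (fast intramolecular insertion) set against the slow transmetalation of an alkylboronic acid. Anhydrous K3PO4 is chosen because loss of the C6 silyl group would let the phenoxide expel the para benzylic chloride as a quinone methide, and because this base is too weak to remove the C1–H.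

Step 17
Reactants: 28 O-tert-butyldimethylsilyl diaporindene G
Product: 29 diaporindene G (1R,2′S)
Conditions: Bu4NF, AcOH, THF, 0 °C
Reagents that add atoms: none
Why: Fluoride-induced desilylation of the aryl silyl ether is fast, and buffering with acetic acid keeps the medium non-basic so that the C1–H and the exocyclic alkene are not disturbed.

Compound list
1 | 3-methylbut-2-en-1-ol | CC(C)=CCO | starting material
2 | [(2R)-3,3-dimethyloxiran-2-yl]methanol | OC[C@H]1OC1(C)C | intermediate
3 | [(2R)-3,3-dimethyloxiran-2-yl]methyl 3-nitrobenzenesulfonate | O=S(=O)(OC[C@H]1OC1(C)C)c1cccc([N+](=O)[O-])c1 | intermediate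
4 | 2-hydroxy-3-methoxy-5-methylbenzaldehyde | COc1cc(C)cc(C=O)c1O | starting material
5 | 2,3-dihydroxy-5-methylbenzaldehyde | Cc1cc(O)c(O)c(C=O)c1 | intermediate
6 | epoxy ether phenoxide: sodium 2-formyl-4-methyl-6-{[(2R)-3,3-dimethyloxiran-2-yl]methoxy}phenolate | [Na+].[O-]c1c(C=O)cc(C)cc1OC[C@H]1OC1(C)C | intermediate
7 | tertiary sodium alkoxide of the (2′S)-benzodioxane aldehyde | O=Cc1cc(C)cc2c1O[C@H](C(C)(C)[O-])CO2.[Na+] | intermediate
8 | ring B aldehyde, (2′S)-8′-formyl-6′-methyl-2′-[2-(triethylsilyloxy)propan-2-yl]-2′,3′-dihydro-1′,4′-benzodioxine | O=Cc1cc(C)cc2c1O[C@H](C(C)(C)O[Si](CC)(CC)CC)CO2 | intermediate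
9 | (E)-3-(ring B)prop-2-enal, (2′S) | O=C/C=C/c1cc(C)cc2c1O[C@H](C(C)(C)O[Si](CC)(CC)CC)CO2 | intermediate
10 | tert-butyl (S)-2-amino-3,3-dimethylbutanoate | CC(C)(C)[C@H](N)C(=O)OC(C)(C)C | starting material
11 | (E,E)-1-azadiene from 9 and 10 | CC(C)(C)[C@H](/N=C/C=C/c1cc(C)cc2c1O[C@H](C(C)(C)O[Si](CC)(CC)CC)CO2)C(=O)OC(C)(C)C | intermediate
12 | 2-bromo-6-hydroxybenzaldehyde | O=Cc1c(O)cccc1Br | starting material
13 | 2-bromo-3-(chloromethyl)-6-hydroxybenzaldehyde | O=Cc1c(O)ccc(CCl)c1Br | intermediate
14 | 2-bromo-6-hydroxy-3-(hydroxymethyl)benzaldehyde | O=Cc1c(O)ccc(CO)c1Br | intermediate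
15 | 2-bromo-6-(TBS-oxy)-3-[(TBS-oxy)methyl]benzaldehyde | O=Cc1c(O[Si](C)(C)C(C)(C)C)ccc(CO[Si](C)(C)C(C)(C)C)c1Br | intermediate
16 | ring A bromide, 1,3-dioxolane of 15 | Brc1c(CO[Si](C)(C)C(C)(C)C)ccc(O[Si](C)(C)C(C)(C)C)c1C1OCCO1 | intermediate
17 | arylmagnesium bromide from 16 | Br[Mg]c1c(CO[Si](C)(C)C(C)(C)C)ccc(O[Si](C)(C)C(C)(C)C)c1C1OCCO1 | intermediate
18 | adduct aldimine, (1R), auxiliary (S), (2′S) | CC(C)(C)[C@H](/N=C/C[C@H](c1c(CO[Si](C)(C)C(C)(C)C)ccc(O[Si](C)(C)C(C)(C)C)c1C3OCCO3)c1cc(C)cc2c1O[C@H](C(C)(C)O[Si](CC)(CC)CC)CO2)C(=O)OC(C)(C)C | intermediate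
19 | (R)-3,3-diarylpropanal, (2′S) | O=CC[C@H](c1c(CO[Si](C)(C)C(C)(C)C)ccc(O[Si](C)(C)C(C)(C)C)c1C3OCCO3)c1cc(C)cc2c1O[C@H](C(C)(C)O[Si](CC)(CC)CC)CO2 | intermediate
20 | enol triflate of 19 (Z isomer drawn), (1R,2′S) | O=S(=O)(O/C=C\[C@H](c1c(CO[Si](C)(C)C(C)(C)C)ccc(O[Si](C)(C)C(C)(C)C)c1C3OCCO3)c1cc(C)cc2c1O[C@H](C(C)(C)O[Si](CC)(CC)CC)CO2)C(F)(F)F | intermediate
21 | lithium acetylide, (1R,2′S) | [Li]C#C[C@H](c1c(CO[Si](C)(C)C(C)(C)C)ccc(O[Si](C)(C)C(C)(C)C)c1C3OCCO3)c1cc(C)cc2c1O[C@H](C(C)(C)O[Si](CC)(CC)CC)CO2 | intermediate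
22 | protected propargylic diarylmethane, (1R,2′S) | CC#C[C@H](c1c(CO[Si](C)(C)C(C)(C)C)ccc(O[Si](C)(C)C(C)(C)C)c1C3OCCO3)c1cc(C)cc2c1O[C@H](C(C)(C)O[Si](CC)(CC)CC)CO2 | intermediate
23 | hydroxy aldehyde, (1R,2′S) | CC#C[C@H](c1c(CO)ccc(O[Si](C)(C)C(C)(C)C)c1C=O)c1cc(C)cc2c1O[C@H](C(C)(C)O)CO2 | intermediate
24 | benzylic chloride, cyclisation precursor, (1R,2′S) | CC#C[C@H](c1c(CCl)ccc(O[Si](C)(C)C(C)(C)C)c1C=O)c1cc(C)cc2c1O[C@H](C(C)(C)O)CO2 | intermediate
25 | methylboronic acid | CB(O)O | starting material
26 | benzylpalladium chloride (phosphine ligands omitted), C1 and C2′ unchanged | CC#C[C@H](c1c(C[Pd]Cl)ccc(O[Si](C)(C)C(C)(C)C)c1C=O)c1cc(C)cc2c1O[C@H](C(C)(C)O)CO2 | intermediate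
27 | vinylpalladium chloride (phosphine ligands omitted; Pd cis to C3), C1 and C2′ unchanged | C/C([Pd]Cl)=C1/Cc2ccc(O[Si](C)(C)C(C)(C)C)c(C=O)c2[C@@H]1c1cc(C)cc2c1O[C@H](C(C)(C)O)CO2 | intermediate
28 | O-tert-butyldimethylsilyl diaporindene G, (1R,2′S) | CC(C)=C1Cc2ccc(O[Si](C)(C)C(C)(C)C)c(C=O)c2[C@@H]1c1cc(C)cc2c1O[C@H](C(C)(C)O)CO2 | intermediate
29 | diaporindene G, (1R,2′S) | CC(C)=C1Cc2ccc(O)c(C=O)c2[C@@H]1c1cc(C)cc2c1O[C@H](C(C)(C)O)CO2 | target

Total step count: 17. Longest linear sequence: 12 steps (1, 2, 4, 5, 6, 11, 12, 13, 14, 15, 16, 17).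

Steps most likely to fail

Step 16. Three processes may intervene. Methyl may be transferred to the benzylpalladium species before the ring closes. The vinylpalladium species may be protonated. The C6 silyl group may be lost, after which chloride is expelled through a quinone methide. The fallback splits the domino into two operations and sets out from 24. The same carbopalladation is ended by boryl instead of methyl transfer (B2pin2, KOAc, PdCl2(dppf), dioxane, 70 °C), a capture that needs only acetate as base, and gives the exocyclic alkenyl pinacolboronate F1. A separate Suzuki–Miyaura methylation of F1 with MeI (PdCl2(dppf), K3PO4, DMF, 50 °C), run on a substrate that no longer holds a benzylic chloride, comes back to the route at 28.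

Step 11. The aryl group is flanked by two ortho substituents, so the 1,4-addition may be sluggish, may give way to 1,2-addition, or may show poor facial selectivity. The fallback uses a flatter, doubly activated acceptor that is also an alkyne precursor, and sets out from 8 and the Grignard reagent 17. Knoevenagel condensation of 8 with commercial 3-methylisoxazol-5(4H)-one gives the arylidene isoxazolone F2. Reagent 17 then adds in a conjugate sense to give the 4-(diarylmethyl)isoxazol-5(2H)-one F3 as two C1 epimers. These are diastereomers because of C2′, so chromatography separates them. Nitrosative cleavage of the (1R) epimer (NaNO2, FeSO4, aq. AcOH, rt) forms the triple bond under weakly acidic conditions and comes back to the route at 22, bypassing steps 5, 6, 12 and 13. Any partial loss of acid-labile groups is harmless because step 14 removes them.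

Step 13. The strong amide base may deprotonate C1. That would lead to isomerisation towards the conjugated allene and to erosion of the C1 configuration. The fallback builds the triple bond without strong base near an unsaturated C1 and sets out from 19.
- Pinnick oxidation (NaClO2, NaH2PO4, 2-methylbut-2-ene) gives the acid F4.
- Esterification (allyl alcohol, EDC, DMAP) gives the allyl ester F5.
- Enolate acetylation (LiN(iPr)2, then 1-acetylimidazole, −78 °C) gives the β-keto ester F6.
- Triflation under non-chelating conditions (KN(SiMe3)2, 18-crown-6, PhNTf2) gives the enol triflate F7, with carboxyl and triflate anti.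
- Deallylation with Pd(PPh3)4 and morpholine at rt triggers decarboxylative anti elimination and comes back to the route at 22.

Further compounds
F1 | step 16 | exocyclic alkenyl pinacolboronate (boron cis to C3), (1R,2′S) | C/C(B3OC(C)(C)C(C)(C)O3)=C1/Cc2ccc(O[Si](C)(C)C(C)(C)C)c(C=O)c2[C@@H]1c1cc(C)cc2c1O[C@H](C(C)(C)O)CO2
F2 | step 11 | (Z)-4-(ring B methylidene)-3-methylisoxazol-5(4H)-one, (2′S) | O=C1ON=C(C)/C1=C/c1cc(C)cc2c1O[C@H](C(C)(C)O[Si](CC)(CC)CC)CO2
F3 | step 11 | 4-(diarylmethyl)-3-methylisoxazol-5(2H)-one, (1R) epimer after separation, (2′S) | CC1=C([C@H](c2c(CO[Si](C)(C)C(C)(C)C)ccc(O[Si](C)(C)C(C)(C)C)c2C3OCCO3)c2cc(C)cc3c2O[C@H](C(C)(C)O[Si](CC)(CC)CC)CO3)C(=O)ON1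
F4 | step 13 | (R)-3,3-diarylpropanoic acid, (2′S) | OC(=O)C[C@H](c1c(CO[Si](C)(C)C(C)(C)C)ccc(O[Si](C)(C)C(C)(C)C)c1C3OCCO3)c1cc(C)cc2c1O[C@H](C(C)(C)O[Si](CC)(CC)CC)CO2
F5 | step 13 | allyl (R)-3,3-diarylpropanoate, (2′S) | C=CCOC(=O)C[C@H](c1c(CO[Si](C)(C)C(C)(C)C)ccc(O[Si](C)(C)C(C)(C)C)c1C3OCCO3)c1cc(C)cc2c1O[C@H](C(C)(C)O[Si](CC)(CC)CC)CO2
F6 | step 13 | allyl 2-acetyl-3,3-diarylpropanoate (C2 epimers), (1R,2′S) | C=CCOC(=O)C(C(C)=O)[C@H](c1c(CO[Si](C)(C)C(C)(C)C)ccc(O[Si](C)(C)C(C)(C)C)c1C3OCCO3)c1cc(C)cc2c1O[C@H](C(C)(C)O[Si](CC)(CC)CC)CO2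
F7 | step 13 | enol triflate of F6 (carboxyl and triflate anti), (1R,2′S) | C=CCOC(=O)/C([C@H](c1c(CO[Si](C)(C)C(C)(C)C)ccc(O[Si](C)(C)C(C)(C)C)c1C3OCCO3)c1cc(C)cc2c1O[C@H](C(C)(C)O[Si](CC)(CC)CC)CO2)=C(\C)OS(=O)(=O)C(F)(F)F
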